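## Structural features

The target is an isoflavan: a chroman (aromatic ring A fused to the dihydropyran ring C) whose C3 carries ring B through C1'. Ring A has a phloroglucinol pattern (O1 on C8a, methoxyls on C5 and C7), a prenyl group on C6 between the two methoxyls and one hydrogen on C8. Ring B is a 2-hydroxy-3-prenyl-1,4-benzoquinone with carbonyls at C2' and C5', the acidic enol at C4', a prenyl group at C3' and one hydrogen at C6'. The only stereocentre is C3 (R), with no stereogenic neighbour. Its hydrogen is γ to the C5' carbonyl and β to the O1 aryloxy group, so base can erase it through a quinone methide tautomer or open ring C. The fragile groups are the two trisubstituted alkenes (no heterogeneous hydrogenation, no hydroboration, no strong acid, least of all where a free hydroxyl sits beside a prenyl group as at C4'/C3'), the electrophilic hydroxyquinone with its open C6' position, and the electron-rich ring A, which excludes strong one-electron oxidants. The real difficulty is ring B: five substituents in a fixed order (O, prenyl, O, O, H from C2' to C6') on a ring that must be bonded to a configured sp3 carbon. The key step uses the fact that C2'–C3'–C4'–C5' with its three oxygens and the prenyl group is a squaric acid unit, while C1'=C6' is a vinyl group on C3. A 4-alkenyl-4-hydroxycyclobutenone therefore holds all six ring B carbons, and thermal ring expansion closes C1'–C2'.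

## Logic of the disconnections

**26 to 25 to 24.** No skeletal bond is cut. The C4' enol is masked as a tert-butyl ether and the quinone is taken back to the hydroquinone. This keeps the hydroxyquinone out of all organometallic and thermal steps and lets it be unveiled by acid, not by base, which would threaten C3 and the open C6' position. The demand is an oxidant that spares ring A and an acidolysis faster than protonation of the prenyl alkenes.

**24 to 21 (key).** The C1'–C2' bond of ring B is cut, so the aromatic ring becomes a four-membered ring carrying an alkene. This reduces a pentasubstituted arene of defined substitution order to the adduct of two fragments. The demand is a neutral, air-free thermal ring opening in which the hydroxyl turns outward and closure occurs through carbon, with C3 a spectator.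

**21 to 19 and 20 (20 from 14).** The bond between the carbinol carbon (future C5') and the vinyl carbon (future C6') is cut. It is the only bond joining the chroman half to the squarate half, so the route becomes convergent. The demand is attack at the ketone carbonyl of 19 next to the alkoxy carbon, since that site decides the order of substituents in ring B. Addition must also outrun proton transfer from the allylic CH2 of 19, and the alkene geometry of 14 must be kept.

**19 to 18 to 16 and 17 (17 from 15).** The C3'–CH2 bond of the ring B prenyl group is cut. The gain is a symmetric, purchasable four-carbon unit. The demand is attack through the primary terminus of the allylic metal and a rearrangement that keeps one tert-butyl ether.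

**14 to 13 to 12 to 11.** The C1'=C6' double bond is cut, with C6' added as a one-carbon unit to the formyl carbon. The gain is a carboxylic acid whose stereocentre can be set by hydrogenation. The demand is that 13, with its enolisable β-aryloxy stereocentre, meets only non-basic reagents, and that the olefination is (E)-selective.

**11 to 10.** No skeletal bond is cut; the stereocentre is traced to a flat alkene. The demand is face selectivity at C3 and reduction of the conjugated alkene only.

**10 to 9 to 7 and 8.** O1–C2 and C3=C4 of ring C are cut; 8 supplies C2, C3 and the carboxyl carbon. The gain is a salicylaldehyde. The demand is that the hindered, electron-rich aldehyde still condenses.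

**7 to 6.** The C4a–C4 bond is cut (formyl group). Because 6 is symmetric with its para position blocked, only one site is open.

**6 to 5 to 2 and 3 (via 4); 2 to 1.** The C6–CH2 bond of the ring A prenyl group is cut. The demand is metalation between the two methoxyls and not beside the phenolic oxygen, which a bulky silyl ether secures, and alkylation through the primary carbon of 3.

## Other disconnections considered

**Alternative 1:** The cut is C3–C4 and O1–C2 of ring C at the lactone oxidation level. Ring A arrives as an o-quinone methide released from 3,5-dimethoxy-4-prenyl-2-[(phenylsulfonyl)methyl]phenol A2, and ring B as [2,4-bis(methoxymethoxy)-3-prenylphenyl]acetic acid A3. In the forward step, base frees the methide, the chiral isothiourea-bound enolate of activated A3 adds to the methide carbon, and the phenoxide lactonises to dihydrocoumarin A1.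

- In its favour: it is convergent, joins both aromatic rings and sets C3 in one metal-free catalytic step without pressure equipment. The ring B partner is a resorcinol whose prenyl group sits between two directing ethers. On convergence and on creating C3 in the bond-forming event it is equal to or better than the chosen plan.
- Against it here: C2 of A1 is a carbonyl that must be taken down to CH2 by reductive opening and re-closure of the ether. C3–H of A1 is benzylic and α to a lactone carbonyl under the same base that frees the methide. The methide from A2 is unsubstituted at carbon and prone to self-condensation. Ring B of A1 has only two of the three oxygens, so C5' must be oxidised last, on a free resorcinol obtained by acidic acetal removal beside a prenyl group and in the presence of ring A.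
- Comparison: the chosen plan takes all ring B oxygens and the prenyl group from the squarate, while this plan postpones the hardest regiochemical problem. Mechanistically, enolate chemistry beside an acidic stereocentre stands against a neutral pericyclic cascade. Step counts should be close, the convergence being offset by three or four adjustment steps after A1.

**Alternative 2:** The cut is C3–C1' together with a temporary C4–O bond. The partners are 5,7-dimethoxy-6-prenyl-2H-chromene A5 and 2-methoxy-3-prenyl-1,4-benzoquinone A6. The chiral Lewis acid TiCl2(TADDOLate) activates A6, C3 of A5 attacks C5 of the quinone, and the C4 benzylic cation is captured by the neighbouring quinone oxygen to give cis-pterocarpan A4. Reductive cleavage of the benzylic C–O bond of A4 (lithium in liquid ammonia, since hydrogenolysis and ionic hydrogenation endanger the prenyl groups) would lead to the methyl ether hydroquinone listed as F13.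

- In its favour: it is the shortest and most convergent plan. C3–C1' and the stereocentre are made in one step from two flat partners, and A5 should be reachable from 6 in about two steps. On step economy and convergence it is better than the chosen plan.
- Against it here: enantiocontrol rests on a stoichiometric chiral Lewis acid whose face discrimination for a 5-alkoxy chromene is not assured. (2+2) adducts and the other regiochemistry of attack can compete, and the Lewis acid meets three trisubstituted alkenes. An acid-labile ether cannot be carried on A6, so the quinone ether must be methyl and the end game is the aqueous base hydrolysis that the chosen plan avoids. A second stereocentre is made only to be destroyed.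
- Comparison: structurally it buys ring B ready-made, which is equal in regiochemical security only if the attack at C5 is clean. Mechanistically it is a stepwise cationic process against a thermal electrocyclic one. It is shorter, but with weaker control of configuration and a riskier last step.

**Alternative 3:** The cut is in ring A (C8a–C4a, C5–C6 and C8–C8a). The partners are 3-methoxy-2-prenylcyclobut-2-en-1-one A8 and the chiral methoxyalkyne A9. On heating, A8 opens to a vinylketene, adds to A9 in a (2+2) sense, and the resulting vinylcyclobutenone opens and closes by 6π-electrocyclisation to phenol A7 (Danheiser benzannulation). Desilylation and Mitsunobu closure of O1–C2 would follow.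

- In its favour: the ring A substitution pattern follows from the polarity of ketene and ynol ether, so the prenyl-between-methoxyls problem disappears and the free phenol emerges at C8a. As a reagent-free, neutral vinylketene cascade it is the mechanistic equal of the chosen key step.
- Against it here: the cascade is spent on ring A, which the chosen plan buys as 1 and dresses in four simple steps. The stereocentre must already be present in A9 and be made by separate asymmetric chemistry. A8 and A9 are sensitive, multi-step building blocks. Ring B of A7 again carries only two oxygens, so the late oxidation and acidic acetal removal of alternative 1 remain.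
- Comparison: equal in mildness of the key step, poorer in what that step achieves for this target, and clearly longer.

Key step: step 14

Remark 1: prenyl means 3-methylbut-2-en-1-yl. The C3 descriptor is S in 11 and 13 (carboxyl or formyl outranks C2) and R in 12, 14 and all later compounds, with no change in spatial arrangement.

Remark 2: the (R) antipode of BINAP is assumed to give (S)-11, by analogy with (E)-2-alkylcinnamic acids (same alkene geometry; opposite descriptor because CH2O outranks CH2Ar). The sense is to be confirmed on 11 or 12 and the ligand antipode exchanged if necessary.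

Remark 3: 16 is treated as a purchasable squarate ester.

## Steps

Step 1
Reactants: 1 3,5-dimethoxyphenol
Product: 2 (3,5-dimethoxyphenoxy)tri(propan-2-yl)silane
Conditions: TIPSCl, imidazole, DMF, rt
Reagents that add atoms: chlorotri(propan-2-yl)silane, CC(C)[Si](Cl)(C(C)C)C(C)C
Why: Phenol silylation; the bulky, non-coordinating silyl ether ensures that the next metalation is steered by the two methoxyls and not by the phenolic oxygen.

Step 2
Reactants: 2 (3,5-dimethoxyphenoxy)tri(propan-2-yl)silane; 3 1-bromo-3-methylbut-2-ene (prenyl bromide)
Product: 5 [3,5-dimethoxy-4-prenylphenoxy]tri(propan-2-yl)silane, via aryllithium 4 (not isolated)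
Conditions: n-BuLi, TMEDA, THF, 0 °C to rt; then 3, −78 °C to rt
Reagents that add atoms: none
Why: Directed ortho-metalation at the one hydrogen flanked by two methoxyls (para to the silyl ether), followed by SN2 alkylation at the primary carbon of the allylic bromide.

Step 3
Reactants: 5 [3,5-dimethoxy-4-prenylphenoxy]tri(propan-2-yl)silane
Product: 6 3,5-dimethoxy-4-prenylphenol
Conditions: Bu4NF, THF, 0 °C
Reagents that add atoms: none
Why: Fluoride desilylation of an aryl silyl ether; neutral toward the prenyl group and the methyl ethers.

Step 4
Reactants: 6 3,5-dimethoxy-4-prenylphenol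
Product: 7 6-hydroxy-2,4-dimethoxy-3-prenylbenzaldehyde
Conditions: MgCl2, Et3N, (CH2O)n, MeCN, reflux; cold 1 M HCl work-up
Reagents that add atoms: paraformaldehyde (as formaldehyde), C=O
Why: Magnesium-mediated ortho-formylation (Casnati–Skattebøl): the magnesium phenoxide delivers formaldehyde to the ortho carbon and a second formaldehyde oxidises the benzylic alkoxide. The phenol is symmetric with its para position blocked, so one product is possible, and no strong acid meets the prenyl group.

Step 5
Reactants: 7 6-hydroxy-2,4-dimethoxy-3-prenylbenzaldehyde; 8 prop-2-enenitrile (acrylonitrile)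
Product: 9 5,7-dimethoxy-6-prenyl-2H-chromene-3-carbonitrile
Conditions: DABCO, neat 8 (excess), 80 °C
Reagents that add atoms: none
Why: Amine-mediated chromene annulation of a salicylaldehyde with an acrylic acceptor (oxa-Michael addition, intramolecular aldol condensation, dehydration; Baylis–Hillman type), forming O1–C2 and C3=C4.

Step 6
Reactants: 9 5,7-dimethoxy-6-prenyl-2H-chromene-3-carbonitrile
Product: 10 5,7-dimethoxy-6-prenyl-2H-chromene-3-carboxylic acid
Conditions: 10% aq NaOH, EtOH, reflux; then HCl to pH 2, 0 °C
Reagents that add atoms: water, O; sodium hydroxide, [Na+].[OH-]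
Why: Alkaline hydrolysis of a conjugated nitrile to the carboxylate; the chromene, ethers and prenyl group are inert to hydroxide, and acidification is brief and cold.

Step 7
Reactants: 10 5,7-dimethoxy-6-prenyl-2H-chromene-3-carboxylic acid
Product: 11 (3S)-5,7-dimethoxy-6-prenyl-3,4-dihydro-2H-chromene-3-carboxylic acid
Conditions: Ru(OAc)2[(R)-BINAP] (1 mol%), H2 (20 atm), MeOH, 25 °C
Reagents that add atoms: none
Why: Carboxylate-directed asymmetric hydrogenation of an α,β-unsaturated acid: the substrate binds ruthenium through the carboxylate, so only C3=C4 is reduced and the isolated prenyl alkene is left. The chiral diphosphine decides the face on which hydrogen reaches C3, and the (R) ligand is expected to give the (S) acid (see Remark 2).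

Step 8
Reactants: 11 (3S)-5,7-dimethoxy-6-prenyl-3,4-dihydro-2H-chromene-3-carboxylic acid
Product: 12 [(3R)-5,7-dimethoxy-6-prenyl-3,4-dihydro-2H-chromen-3-yl]methanol
Conditions: LiAlH4, THF, 0 °C to rt
Reagents that add atoms: none
Why: Hydride reduction of a carboxylic acid to the primary alcohol; the carboxylate cannot enolise, so C3 is untouched, and alkenes are inert.

Step 9
Reactants: 12 [(3R)-5,7-dimethoxy-6-prenyl-3,4-dihydro-2H-chromen-3-yl]methanol
Product: 13 (3S)-5,7-dimethoxy-6-prenyl-3,4-dihydro-2H-chromene-3-carbaldehyde
Conditions: Dess–Martin periodinane, NaHCO3, CH2Cl2, 0 °C; used crude at once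
Reagents that add atoms: none
Why: Dess–Martin oxidation under bicarbonate buffer is neither basic nor acidic, which protects the enolisable, β-aryloxy stereocentre and the prenyl group.

Step 10
Reactants: 13 (3S)-5,7-dimethoxy-6-prenyl-3,4-dihydro-2H-chromene-3-carbaldehyde
Product: 14 (3R)-3-[(E)-2-iodoethenyl]-5,7-dimethoxy-6-prenyl-3,4-dihydro-2H-chromene
Conditions: CrCl2, CHI3, THF/1,4-dioxane, 0 °C to rt
Reagents that add atoms: iodoform, IC(I)I
Why: Takai olefination: divalent chromium converts iodoform into a geminal dichromium species that adds to the aldehyde and eliminates to the (E)-iodoalkene under non-basic conditions, so C3 is not epimerised. Any minor (Z) isomer is removed by chromatography.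

Step 11
Reactants: 15 1-chloro-3-methylbut-2-ene (prenyl chloride); 16 3,4-di-tert-butoxycyclobut-3-ene-1,2-dione (di-tert-butyl squarate)
Product: 18 2,3-di-tert-butoxy-4-hydroxy-4-prenylcyclobut-2-en-1-one (racemic), via prenylbarium chloride 17 (not isolated)
Conditions: BaI2, lithium biphenylide LiC12H10, THF, rt (activated Ba); 15, −78 °C; then 16, −78 °C; aq NH4Cl
Reagents that add atoms: none
Why: Carbonyl allylation with an allylic barium reagent, which at low temperature reacts through its primary carbon without allylic transposition and adds 1,2 to one of the two equivalent squarate carbonyls. The carbinol centre is racemic and is destroyed in step 12.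

Step 12
Reactants: 18 2,3-di-tert-butoxy-4-hydroxy-4-prenylcyclobut-2-en-1-one
Product: 19 3-tert-butoxy-4-prenylcyclobut-3-ene-1,2-dione
Conditions: (CF3CO)2O, THF, −78 °C; then aq NaHCO3
Reagents that add atoms: none
Why: Standard squarate-adduct rearrangement: acylation of the tertiary alcohol, ionisation to the alkoxy-stabilised cyclobutenyl cation, and loss of the tert-butyl group from the oxocarbenium ion give the dione. The low temperature spares the second tert-butyl ether.

Step 13
Reactants: 14 (3R)-3-[(E)-2-iodoethenyl]-5,7-dimethoxy-6-prenyl-3,4-dihydro-2H-chromene; 19 3-tert-butoxy-4-prenylcyclobut-3-ene-1,2-dione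
Product: 21 3-tert-butoxy-4-hydroxy-4-{(E)-2-[(3R)-5,7-dimethoxy-6-prenyl-3,4-dihydro-2H-chromen-3-yl]ethenyl}-2-prenylcyclobut-2-en-1-one (both carbinol epimers), via vinyllithium 20 (not isolated)
Conditions: t-BuLi (2 equiv), Et2O, −78 °C; cannulated into 19 (slight excess), THF, −78 °C; aq NH4Cl
Reagents that add atoms: none
Why: Iodine–lithium exchange with retention of alkene geometry, then 1,2-addition to the more electrophilic ketone carbonyl of 19 (the one bonded to the alkoxy carbon; the other is a deactivated vinylogous ester carbonyl). This site selectivity fixes the ring B substitution order, and the epimer mixture at the carbinol is without consequence.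

Step 14
Reactants: 21 3-tert-butoxy-4-hydroxy-4-{(E)-2-[(3R)-5,7-dimethoxy-6-prenyl-3,4-dihydro-2H-chromen-3-yl]ethenyl}-2-prenylcyclobut-2-en-1-one
Product: 24 2-tert-butoxy-5-[(3R)-5,7-dimethoxy-6-prenyl-3,4-dihydro-2H-chromen-3-yl]-3-prenylbenzene-1,4-diol, via dienylketene 22 (not isolated), via cyclohexadienone 23 (not isolated)
Conditions: toluene (degassed, 0.02 M), 110 °C, Ar
Reagents that add atoms: none
Why: This is the thermal ring expansion of a 4-alkenyl-4-hydroxycyclobutenone to a hydroquinone (Moore rearrangement). Conrotatory 4π opening breaks the bond between the carbonyl carbon and the carbinol carbon; the donor hydroxyl rotates outward, which places the alkenyl group inward, cis to the ketene, in 22. A 6π-electrocyclisation then joins the ketene carbon to the distal alkene carbon (the one bonded to C3), forming C1'–C2' and closing ring B as the six-membered carbocycle 23; the trans alkene keeps the chromanyl group on the outside of the folding triene. Enolisation of 23 removes its only new sp3 centre, so the step creates no stereocentre and both carbinol epimers of 21 converge on one aromatic product. The order OH, tert-butoxy, prenyl, OH around ring B is not decided here; it was fixed by the site of addition in step 13. C3 is insulated from the reacting π system by being sp3 and meets neither acid nor base, so its configuration is carried through. The selectivity required is closure of the ketene through carbon, not capture by the enol oxygen, and it is secured by the outward rotation of the hydroxyl and the conjugated alkenyl group; the ketene-bound prenyl group is too short a tether for an intramolecular (2+2) addition. Degassed solvent keeps the hydroquinone from oxidising before isolation.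

Step 15
Reactants: 24 2-tert-butoxy-5-[(3R)-5,7-dimethoxy-6-prenyl-3,4-dihydro-2H-chromen-3-yl]-3-prenylbenzene-1,4-diol
Product: 25 2-tert-butoxy-5-[(3R)-5,7-dimethoxy-6-prenyl-3,4-dihydro-2H-chromen-3-yl]-3-prenylcyclohexa-2,5-diene-1,4-dione
Conditions: Ag2O, Na2SO4, Et2O, rt
Reagents that add atoms: none
Why: Two-electron oxidation of a hydroquinone to the quinone by Ag2O; the reagent is too mild to attack ring A or the prenyl groups, which a strong one-electron oxidant would not spare.

Step 16
Reactants: 25 2-tert-butoxy-5-[(3R)-5,7-dimethoxy-6-prenyl-3,4-dihydro-2H-chromen-3-yl]-3-prenylcyclohexa-2,5-diene-1,4-dione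
Product: 26 5-[(3R)-5,7-dimethoxy-6-prenyl-3,4-dihydro-2H-chromen-3-yl]-2-hydroxy-3-prenylcyclohexa-2,5-diene-1,4-dione (target)
Conditions: CF3CO2H (10 vol%), CH2Cl2, 0 °C, short contact, argon sweep; cold pH 7 buffer quench
Reagents that add atoms: none
Why: Acidolysis of a vinylogous tert-butyl ester: protonation at the quinone carbonyl and loss of the tert-butyl cation as 2-methylpropene release the vinylogous acid far faster than the prenyl alkenes are protonated. No base is used, so C3 and the open C6' position are not endangered.

## Compound list

1 | 3,5-dimethoxyphenol | COc1cc(O)cc(OC)c1 | starting material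
2 | (3,5-dimethoxyphenoxy)tri(propan-2-yl)silane | COc1cc(O[Si](C(C)C)(C(C)C)C(C)C)cc(OC)c1 | intermediate
3 | 1-bromo-3-methylbut-2-ene (prenyl bromide) | CC(C)=CCBr | starting material
4 | [2,6-dimethoxy-4-(triisopropylsilyloxy)phenyl]lithium | [Li]c1c(OC)cc(O[Si](C(C)C)(C(C)C)C(C)C)cc1OC | intermediate (not isolated)
5 | [3,5-dimethoxy-4-prenylphenoxy]tri(propan-2-yl)silane | COc1cc(O[Si](C(C)C)(C(C)C)C(C)C)cc(OC)c1CC=C(C)C | intermediate
6 | 3,5-dimethoxy-4-prenylphenol | COc1cc(O)cc(OC)c1CC=C(C)C | intermediate
7 | 6-hydroxy-2,4-dimethoxy-3-prenylbenzaldehyde | COc1cc(O)c(C=O)c(OC)c1CC=C(C)C | intermediate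
8 | prop-2-enenitrile (acrylonitrile) | C=CC#N | starting material
9 | 5,7-dimethoxy-6-prenyl-2H-chromene-3-carbonitrile | COc1cc2OCC(C#N)=Cc2c(OC)c1CC=C(C)C | intermediate
10 | 5,7-dimethoxy-6-prenyl-2H-chromene-3-carboxylic acid | COc1cc2OCC(C(=O)O)=Cc2c(OC)c1CC=C(C)C | intermediate
11 | (3S)-5,7-dimethoxy-6-prenyl-3,4-dihydro-2H-chromene-3-carboxylic acid | COc1cc2c(c(OC)c1CC=C(C)C)C[C@H](C(=O)O)CO2 | intermediate
12 | [(3R)-5,7-dimethoxy-6-prenyl-3,4-dihydro-2H-chromen-3-yl]methanol | COc1cc2c(c(OC)c1CC=C(C)C)C[C@H](CO)CO2 | intermediate
13 | (3S)-5,7-dimethoxy-6-prenyl-3,4-dihydro-2H-chromene-3-carbaldehyde | COc1cc2c(c(OC)c1CC=C(C)C)C[C@H](C=O)CO2 | intermediate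
14 | (3R)-3-[(E)-2-iodoethenyl]-5,7-dimethoxy-6-prenyl-3,4-dihydro-2H-chromene | COc1cc2c(c(OC)c1CC=C(C)C)C[C@H](/C=C/I)CO2 | intermediate
15 | 1-chloro-3-methylbut-2-ene (prenyl chloride) | CC(C)=CCCl | starting material
16 | 3,4-di-tert-butoxycyclobut-3-ene-1,2-dione (di-tert-butyl squarate) | CC(C)(C)OC1=C(OC(C)(C)C)C(=O)C1=O | starting material
17 | chloro(3-methylbut-2-en-1-yl)barium (prenylbarium chloride) | CC(C)=CC[Ba]Cl | intermediate (not isolated)
18 | 2,3-di-tert-butoxy-4-hydroxy-4-prenylcyclobut-2-en-1-one (racemic) | CC(C)=CCC1(O)C(OC(C)(C)C)=C(OC(C)(C)C)C1=O | intermediate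
19 | 3-tert-butoxy-4-prenylcyclobut-3-ene-1,2-dione | CC(C)=CCC1=C(OC(C)(C)C)C(=O)C1=O | intermediate
20 | {(E)-2-[(3R)-5,7-dimethoxy-6-prenyl-3,4-dihydro-2H-chromen-3-yl]ethenyl}lithium | COc1cc2c(c(OC)c1CC=C(C)C)C[C@H](/C=C/[Li])CO2 | intermediate (not isolated)
21 | 3-tert-butoxy-4-hydroxy-4-{(E)-2-[(3R)-5,7-dimethoxy-6-prenyl-3,4-dihydro-2H-chromen-3-yl]ethenyl}-2-prenylcyclobut-2-en-1-one (both carbinol epimers) | COc1cc2c(c(OC)c1CC=C(C)C)C[C@H](/C=C/C1(O)C(OC(C)(C)C)=C(CC=C(C)C)C1=O)CO2 | intermediate (key-step precursor)
22 | (3Z,5E)-3-tert-butoxy-4-hydroxy-6-[(3R)-5,7-dimethoxy-6-prenyl-3,4-dihydro-2H-chromen-3-yl]-2-prenylhexa-1,3,5-trien-1-one (dienylketene) | COc1cc2c(c(OC)c1CC=C(C)C)C[C@H](/C=C/C(O)=C(\C(CC=C(C)C)=C=O)OC(C)(C)C)CO2 | intermediate (not isolated)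
23 | 3-tert-butoxy-4-hydroxy-6-[(3R)-5,7-dimethoxy-6-prenyl-3,4-dihydro-2H-chromen-3-yl]-2-prenylcyclohexa-2,4-dien-1-one (either C6 epimer) | COc1cc2c(c(OC)c1CC=C(C)C)C[C@H](C1C=C(O)C(OC(C)(C)C)=C(CC=C(C)C)C1=O)CO2 | intermediate (not isolated)
24 | 2-tert-butoxy-5-[(3R)-5,7-dimethoxy-6-prenyl-3,4-dihydro-2H-chromen-3-yl]-3-prenylbenzene-1,4-diol | COc1cc2c(c(OC)c1CC=C(C)C)C[C@H](c1cc(O)c(OC(C)(C)C)c(CC=C(C)C)c1O)CO2 | intermediate (key-step product)
25 | 2-tert-butoxy-5-[(3R)-5,7-dimethoxy-6-prenyl-3,4-dihydro-2H-chromen-3-yl]-3-prenylcyclohexa-2,5-diene-1,4-dione | COc1cc2c(c(OC)c1CC=C(C)C)C[C@H](C1=CC(=O)C(OC(C)(C)C)=C(CC=C(C)C)C1=O)CO2 | intermediate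
26 | 5-[(3R)-5,7-dimethoxy-6-prenyl-3,4-dihydro-2H-chromen-3-yl]-2-hydroxy-3-prenylcyclohexa-2,5-diene-1,4-dione | COc1cc2c(c(OC)c1CC=C(C)C)C[C@H](C1=CC(=O)C(O)=C(CC=C(C)C)C1=O)CO2 | target

## Step count and least certain steps

Total: 16 steps. Longest linear sequence: 14 steps (steps 1 to 10, then 13 to 16); steps 11 and 12 form the short branch.

**Step 14 (key step).** The likeliest failure is diversion of the ketene: closure through the enol oxygen to a furanone if some material opens with the hydroxyl inward, or partial loss of the tert-butyl group on heating, followed by oxidation of the exposed hydroquinone during isolation. Fallback, from 21 back to 24: the carbinol is silylated (Me3SiCl, Et3N, DMAP, CH2Cl2, 0 °C) to the trimethylsilyl ether of 21 F1. A silyl ether rotates outward like the hydroxyl but cannot add to the ketene. Thermolysis in toluene at 110 °C should give the hydroquinone mono(trimethylsilyl) ether F2 (silyl transfer to the other phenolic oxygen would be harmless). Methanolysis with catalytic pyridinium p-toluenesulfonate at 0 °C returns 24.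

**Step 11.** The likeliest failure is erosion of site selectivity in the allylic metal (attack through the tertiary terminus) or reductive coupling of 15 during formation of 17. Fallback, from 16 back to 18: allylmagnesium bromide CH2=CHCH2MgBr (THF, −78 °C) adds to 16 to give 4-allyl-2,3-di-tert-butoxy-4-hydroxycyclobut-2-en-1-one F3, for which the two termini of the nucleophile are identical. Cross metathesis with excess 2-methylbut-2-ene (second-generation Grubbs catalyst RuCl2(PCy3)(H2IMes)(=CHPh), CH2Cl2, 40 °C) converts the allyl group into prenyl and gives 18.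

**Step 13.** The likeliest failure is proton transfer from the doubly activated CH2 of 19 to the strongly basic vinyllithium, or attack at the vinylogous ester carbonyl. Fallback, from 13 to 25, rejoining after the hydroquinone stage: Colvin homologation of 13 (lithiated trimethylsilyldiazomethane, THF, −78 °C to rt) gives (3R)-3-ethynyl-5,7-dimethoxy-6-prenyl-3,4-dihydro-2H-chromene F4. Its much less basic lithium acetylide (n-BuLi, THF, −78 °C) adds to the same carbonyl of 19 to give the 4-alkynyl-4-hydroxycyclobutenone F5. Heating F5 in toluene at 110 °C effects the alkynyl variant of the same ring expansion (ketene, ring closure to a diradical, hydrogen transfer from the hydroxyl), which forms the same C1'–C2' bond and should give quinone 25 directly.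

**Step 7.** The likeliest failure is insufficient or reversed face selectivity, or slow saturation of the prenyl alkene at long reaction times. Fallback, from 10 back to 12: hydrogenation with Ru(OAc)2(rac-BINAP) gives the racemic acid F6. Its mixed pivalic anhydride (t-BuCOCl, Et3N) is coupled with lithiated (4S)-4-benzyl-1,3-oxazolidin-2-one to give the diastereomeric imides F7 (3S acyl) and F8 (3R acyl), which are separated by chromatography or crystallisation. LiBH4 (THF, one equivalent of water, 0 °C) cleaves F7 to 12 and returns the auxiliary.

**Step 16.** The likeliest failure is acid-induced cyclisation of the new C4' hydroxyl onto the C3' prenyl group, or addition of acid or tert-butyl cation to ring A and the alkenes. Fallback, the methyl ether series with a basic unveiling, from 17 and 20 back to 26: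

- 17 adds to dimethyl squarate F9 to give 4-hydroxy-2,3-dimethoxy-4-prenylcyclobut-2-en-1-one F10.
- (CF3CO)2O, then water, gives 3-methoxy-4-prenylcyclobut-3-ene-1,2-dione F11.
- Addition of 20 as in step 13 gives the methoxy carbinol F12.
- Thermolysis as in step 14 gives the methoxy hydroquinone F13.
- Ag2O gives the methoxyquinone F14.
- 0.1 M NaOH in THF/water at 0 °C for a short time, then acidification to pH 3, hydrolyses the vinylogous ester to 26.

## Further compounds

F1 | step 14 | 3-tert-butoxy-4-{(E)-2-[(3R)-5,7-dimethoxy-6-prenyl-3,4-dihydro-2H-chromen-3-yl]ethenyl}-2-prenyl-4-(trimethylsilyloxy)cyclobut-2-en-1-one | COc1cc2c(c(OC)c1CC=C(C)C)C[C@H](/C=C/C1(O[Si](C)(C)C)C(OC(C)(C)C)=C(CC=C(C)C)C1=O)CO2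
F2 | step 14 | 3-tert-butoxy-6-[(3R)-5,7-dimethoxy-6-prenyl-3,4-dihydro-2H-chromen-3-yl]-2-prenyl-4-(trimethylsilyloxy)phenol | COc1cc2c(c(OC)c1CC=C(C)C)C[C@H](c1cc(O[Si](C)(C)C)c(OC(C)(C)C)c(CC=C(C)C)c1O)CO2
F3 | step 11 | 4-allyl-2,3-di-tert-butoxy-4-hydroxycyclobut-2-en-1-one | C=CCC1(O)C(OC(C)(C)C)=C(OC(C)(C)C)C1=O
F4 | step 13 | (3R)-3-ethynyl-5,7-dimethoxy-6-prenyl-3,4-dihydro-2H-chromene | COc1cc2c(c(OC)c1CC=C(C)C)C[C@H](C#C)CO2
F5 | step 13 | 3-tert-butoxy-4-{[(3R)-5,7-dimethoxy-6-prenyl-3,4-dihydro-2H-chromen-3-yl]ethynyl}-4-hydroxy-2-prenylcyclobut-2-en-1-one | COc1cc2c(c(OC)c1CC=C(C)C)C[C@H](C#CC1(O)C(OC(C)(C)C)=C(CC=C(C)C)C1=O)CO2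
F6 | step 7 | racemic 5,7-dimethoxy-6-prenyl-3,4-dihydro-2H-chromene-3-carboxylic acid | COc1cc2c(c(OC)c1CC=C(C)C)CC(C(=O)O)CO2
F7 | step 7 | (4S)-4-benzyl-3-{[(3S)-5,7-dimethoxy-6-prenyl-3,4-dihydro-2H-chromen-3-yl]carbonyl}-1,3-oxazolidin-2-one | COc1cc2c(c(OC)c1CC=C(C)C)C[C@H](C(=O)N1[C@@H](Cc3ccccc3)COC1=O)CO2
F8 | step 7 | (4S)-4-benzyl-3-{[(3R)-5,7-dimethoxy-6-prenyl-3,4-dihydro-2H-chromen-3-yl]carbonyl}-1,3-oxazolidin-2-one | COc1cc2c(c(OC)c1CC=C(C)C)C[C@@H](C(=O)N1[C@@H](Cc3ccccc3)COC1=O)CO2
F9 | step 16 | 3,4-dimethoxycyclobut-3-ene-1,2-dione (dimethyl squarate) | COC1=C(OC)C(=O)C1=O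
F10 | step 16 | 4-hydroxy-2,3-dimethoxy-4-prenylcyclobut-2-en-1-one | CC(C)=CCC1(O)C(OC)=C(OC)C1=O
F11 | step 16 | 3-methoxy-4-prenylcyclobut-3-ene-1,2-dione | CC(C)=CCC1=C(OC)C(=O)C1=O
F12 | step 16 | 4-hydroxy-3-methoxy-4-{(E)-2-[(3R)-5,7-dimethoxy-6-prenyl-3,4-dihydro-2H-chromen-3-yl]ethenyl}-2-prenylcyclobut-2-en-1-one | COc1cc2c(c(OC)c1CC=C(C)C)C[C@H](/C=C/C1(O)C(OC)=C(CC=C(C)C)C1=O)CO2
F13 | step 16 | 2-methoxy-5-[(3R)-5,7-dimethoxy-6-prenyl-3,4-dihydro-2H-chromen-3-yl]-3-prenylbenzene-1,4-diol | COc1cc2c(c(OC)c1CC=C(C)C)C[C@H](c1cc(O)c(OC)c(CC=C(C)C)c1O)CO2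
F14 | step 16 | 2-methoxy-5-[(3R)-5,7-dimethoxy-6-prenyl-3,4-dihydro-2H-chromen-3-yl]-3-prenylcyclohexa-2,5-diene-1,4-dione | COc1cc2c(c(OC)c1CC=C(C)C)C[C@H](C1=CC(=O)C(OC)=C(CC=C(C)C)C1=O)CO2
A1 | alternative 1 | (R)-3-[2,4-bis(methoxymethoxy)-3-prenylphenyl]-5,7-dimethoxy-6-prenylchroman-2-one | COc1cc2c(c(OC)c1CC=C(C)C)C[C@H](c1ccc(OCOC)c(CC=C(C)C)c1OCOC)C(=O)O2
A2 | alternative 1 | 3,5-dimethoxy-4-prenyl-2-[(phenylsulfonyl)methyl]phenol | COc1cc(O)c(CS(=O)(=O)c2ccccc2)c(OC)c1CC=C(C)C
A3 | alternative 1 | [2,4-bis(methoxymethoxy)-3-prenylphenyl]acetic acid | COCOc1ccc(CC(=O)O)c(OCOC)c1CC=C(C)C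
A4 | alternative 2 | cis-8-hydroxy-1,3,9-trimethoxy-2,10-diprenylpterocarpan | COc1cc2c(c(OC)c1CC=C(C)C)[C@@H]3Oc4c(CC=C(C)C)c(OC)c(O)cc4[C@@H]3CO2
A5 | alternative 2 | 5,7-dimethoxy-6-prenyl-2H-chromene | COc1cc2OCC=Cc2c(OC)c1CC=C(C)C
A6 | alternative 2 | 2-methoxy-3-prenyl-1,4-benzoquinone | COC1=C(CC=C(C)C)C(=O)C=CC1=O
A7 | alternative 3 | (R)-2-{2-[2,4-bis(methoxymethoxy)-3-prenylphenyl]-3-(tert-butyldimethylsilyloxy)propyl}-3,5-dimethoxy-4-prenylphenol | COc1cc(O)c(C[C@H](c2ccc(OCOC)c(CC=C(C)C)c2OCOC)CO[Si](C)(C)C(C)(C)C)c(OC)c1CC=C(C)C
A8 | alternative 3 | 3-methoxy-2-prenylcyclobut-2-en-1-one | COC1=C(CC=C(C)C)C(=O)C1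
A9 | alternative 3 | (R)-tert-butyl{2-[2,4-bis(methoxymethoxy)-3-prenylphenyl]-5-methoxypent-4-yn-1-yloxy}dimethylsilane | COC#CC[C@H](c1ccc(OCOC)c(CC=C(C)C)c1OCOC)CO[Si](C)(C)C(C)(C)C
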